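**Retrosynthetic overview**
1. Target 13 ⇒ ether 11: the C8 prenyl group is installed last, by [3,3] shift of an O7 1,1-dimethylallyl ether made from phenol 7 and carbonate 10, because an alkene would not survive the carbene step.
2. 6 ⇒ 5 (key disconnection C2–C3): in ring C, C2 is a methylene bound only to O1 and C3, and C3 is a methine between the C4 ketone and aryl ring B. C3 is therefore made as a rhodium aryl(acyl)carbene and C2 as the methyl of an ortho-methoxy group on ring A; C–H insertion closes ring C and sets C3 (R).
3. 5 ⇒ 4 ⇒ 2 + 3: diazo transfer onto a deoxybenzoin built by palladium-catalysed α-arylation of acetophenone 2 with bromochromane 3.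
4. Ring order: ring A (in 1) and rings B and D (the benzene and dimethyldihydropyran rings of 3) are bought; ring C is the only ring formed (step 4). After step 4 no amine or alkoxide reagent is added, since C3–H is enolisable.

Key step: step 4

Remark: 1, 3 and 8 are taken as purchasable; Rh2(S-PTAD)4 is assumed to give the 3R series, which is checked on the first run, with Rh2(R-PTAD)4 used if the sense is the reverse; catalyst-bound species of the catalytic cycles are described in the Why lines and carry no number.

**Step 1**
Reactants: 1 4'-hydroxy-2'-methoxyacetophenone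
Product: 2 1-[2-methoxy-4-(triisopropylsilyloxy)phenyl]ethan-1-one
Conditions: TIPSCl, imidazole, DMF, 0 °C → rt
Reagents that add atoms: triisopropylsilyl chloride, CC(C)[Si](Cl)(C(C)C)C(C)C
Why: Imidazole-mediated O-silylation of the phenol; the bulky triisopropylsilyl ether is chosen because it must pass NaOtBu at 80 °C and DBU in steps 2 and 3 and has no C–H bond next to oxygen for a carbene to attack.

**Step 2**
Reactants: 2 1-[2-methoxy-4-(triisopropylsilyloxy)phenyl]ethan-1-one; 3 6-bromo-2,2-dimethylchromane
Product: 4 2-(2,2-dimethylchroman-6-yl)-1-[2-methoxy-4-(triisopropylsilyloxy)phenyl]ethan-1-one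
Conditions: Pd2(dba)3 (1.5 mol%), Xantphos (3.6 mol%), NaOtBu (2.2 equiv.), 2 (1.2 equiv.), toluene, 80 °C
Reagents that add atoms: none
Why: Palladium-catalysed ketone α-arylation, in which the sodium enolate of the methyl ketone couples with the aryl bromide after its oxidative addition to zerovalent palladium, and the wide-bite-angle ligand Xantphos should hold the reaction at monoarylation.

**Step 3**
Reactants: 4 2-(2,2-dimethylchroman-6-yl)-1-[2-methoxy-4-(triisopropylsilyloxy)phenyl]ethan-1-one
Product: 5 2-diazo-2-(2,2-dimethylchroman-6-yl)-1-[2-methoxy-4-(triisopropylsilyloxy)phenyl]ethan-1-one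
Conditions: p-ABSA (1.3 equiv.), DBU (1.5 equiv.), MeCN, 0 °C → rt, dark; quick filtration through neutral alumina, stored cold
Reagents that add atoms: 4-acetamidobenzenesulfonyl azide (p-ABSA), CC(=O)Nc1ccc(cc1)S(=O)(=O)N=[N+]=[N-]
Why: Regitz diazo transfer, in which the methylene between the ketone and the aryl ring is acidic enough for DBU and its enolate attacks the terminal nitrogen of the sulfonyl azide and expels the sulfonamide.

**Step 4**
Reactants: 5 2-diazo-2-(2,2-dimethylchroman-6-yl)-1-[2-methoxy-4-(triisopropylsilyloxy)phenyl]ethan-1-one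
Product: 6 (3R)-3-(2,2-dimethylchroman-6-yl)-7-(triisopropylsilyloxy)chroman-4-one
Conditions: Rh2(S-PTAD)4 (1 mol%), 4 Å MS, CH2Cl2, slow addition of 5, 0 → 40 °C; filtration through a short pad of silica, no amine
Reagents that add atoms: none
Why: Rh2(S-PTAD)4 adds to the diazo carbon of 5 and, after loss of N2, gives the dirhodium-bound aryl(acyl)carbene at the future C3, which takes a hydride-like hydrogen from the ortho O-methyl group while the C2–C3 bond forms in one three-centre transition state. The closest known reactions are the dirhodium-carboxylate-catalysed closures of ortho-alkoxyaryl α-diazo ketones to chroman-4-ones and of ortho-alkoxyaryl diazoacetates to dihydrobenzofurans, both C–H insertions next to an aryl ether oxygen; closure of a six-membered ring onto a methyl ether is the less documented variant. Ring C closes by 1,6-insertion, the six ring atoms being C3, C4, C4a, C8a, O1 and the former methyl carbon C2. C3 is the only new stereocentre and is set at the carbene carbon by the chiral phthalimido(adamantyl)acetate ligands, which leave one carbene face open to the tethered methyl group; C2 becomes an unsubstituted methylene and carries no stereochemistry. The step needs insertion into a primary C–H bond to win over oxonium-ylide formation at the methoxy oxygen, Wolff rearrangement and carbene dimerisation: the substrate has no C–H bond placed for a five-membered closure and no alkene, the methoxy oxygen is a weak donor because it is conjugated with the aryl ketone and its ylide could collapse only by a slow methyl shift and should revert to the carbene, and slow addition keeps the diazo concentration low. From here on C3–H, which lies between the ketone and ring B, is kept away from amine and alkoxide reagents, and the enantiomeric purity is checked after each step.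

**Step 5**
Reactants: 6 (3R)-3-(2,2-dimethylchroman-6-yl)-7-(triisopropylsilyloxy)chroman-4-one
Product: 7 (3R)-3-(2,2-dimethylchroman-6-yl)-7-hydroxychroman-4-one
Conditions: HF·pyridine, THF, 0 °C → rt (polypropylene vessel); pH 7 buffer work-up
Reagents that add atoms: none
Why: Acidic fluoride cleavage of an aryl silyl ether whose phenol is a good leaving group (para to the ketone); the medium holds no base stronger than pyridine, so the enolisable C3 centre should keep its configuration.

**Step 6**
Reactants: 8 2-methylbut-3-en-2-ol
Product: 10 isobutyl 2-methylbut-3-en-2-yl carbonate, via lithium 2-methylbut-3-en-2-olate 9 (not isolated)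
Conditions: n-BuLi, THF, −78 °C; then isobutyl chloroformate, −78 °C → rt
Reagents that add atoms: isobutyl chloroformate, CC(C)COC(=O)Cl
Why: Acylation of the lithium alkoxide of the tertiary allylic alcohol with a chloroformate gives the mixed carbonate that serves as π-allyl precursor.

**Step 7**
Reactants: 7 (3R)-3-(2,2-dimethylchroman-6-yl)-7-hydroxychroman-4-one; 10 isobutyl 2-methylbut-3-en-2-yl carbonate
Product: 11 (3R)-3-(2,2-dimethylchroman-6-yl)-7-[(2-methylbut-3-en-2-yl)oxy]chroman-4-one
Conditions: Pd(PPh3)4 (3 mol%), 10 (1.3 equiv.), 4 Å MS, THF, 0 °C, short reaction time; direct filtration through silica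
Reagents that add atoms: none
Why: Tsuji–Trost-type O-allylation, in which zerovalent palladium ionises 10 with loss of CO2, the isobutoxide is quenched by the acidic phenol, and the phenoxide attacks the π-allyl complex at its more substituted terminus under kinetic control to give the tertiary ether; the low temperature, short time and small excess of 10 limit re-ionisation to the linear ether and base contact at C3.

**Step 8**
Reactants: 11 (3R)-3-(2,2-dimethylchroman-6-yl)-7-[(2-methylbut-3-en-2-yl)oxy]chroman-4-one
Product: 13 (3R)-3-(2,2-dimethylchroman-6-yl)-7-hydroxy-8-(3-methylbut-2-en-1-yl)chroman-4-one, via cyclohexadienone tautomer 12 (not isolated)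
Conditions: Eu(fod)3 (10 mol%), CHCl3 (ethanol-free), 50 °C
Reagents that add atoms: none
Why: Aromatic Claisen rearrangement, a [3,3] shift eased by the gem-dimethyl group and the mild Lewis acid Eu(fod)3, should deliver the allyl terminus to C8 rather than C6 because conjugation of O1 with the C4 ketone gives the C7–C8 bond more double-bond character, after which dienone 12 tautomerises to the phenol without touching C3.

**Compound list**
1 | 4'-hydroxy-2'-methoxyacetophenone | CC(=O)c1ccc(O)cc1OC | starting material
2 | 1-[2-methoxy-4-(triisopropylsilyloxy)phenyl]ethan-1-one | CC(=O)c1ccc(O[Si](C(C)C)(C(C)C)C(C)C)cc1OC | intermediate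
3 | 6-bromo-2,2-dimethylchromane | CC1(C)CCc2cc(Br)ccc2O1 | starting material
4 | 2-(2,2-dimethylchroman-6-yl)-1-[2-methoxy-4-(triisopropylsilyloxy)phenyl]ethan-1-one | COc1cc(O[Si](C(C)C)(C(C)C)C(C)C)ccc1C(=O)Cc1ccc2c(c1)CCC(C)(C)O2 | intermediate
5 | 2-diazo-2-(2,2-dimethylchroman-6-yl)-1-[2-methoxy-4-(triisopropylsilyloxy)phenyl]ethan-1-one | COc1cc(O[Si](C(C)C)(C(C)C)C(C)C)ccc1C(=O)C(=[N+]=[N-])c1ccc2c(c1)CCC(C)(C)O2 | intermediate
6 | (3R)-3-(2,2-dimethylchroman-6-yl)-7-(triisopropylsilyloxy)chroman-4-one | CC(C)[Si](C(C)C)(C(C)C)Oc1ccc2c(c1)OC[C@@H](c1ccc3c(c1)CCC(C)(C)O3)C2=O | intermediate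
7 | (3R)-3-(2,2-dimethylchroman-6-yl)-7-hydroxychroman-4-one | Oc1ccc2c(c1)OC[C@@H](c1ccc3c(c1)CCC(C)(C)O3)C2=O | intermediate
8 | 2-methylbut-3-en-2-ol | C=CC(C)(C)O | starting material
9 | lithium 2-methylbut-3-en-2-olate | C=CC(C)(C)[O-].[Li+] | intermediate
10 | isobutyl 2-methylbut-3-en-2-yl carbonate | C=CC(C)(C)OC(=O)OCC(C)C | intermediate
11 | (3R)-3-(2,2-dimethylchroman-6-yl)-7-[(2-methylbut-3-en-2-yl)oxy]chroman-4-one | C=CC(C)(C)Oc1ccc2c(c1)OC[C@@H](c1ccc3c(c1)CCC(C)(C)O3)C2=O | intermediate
12 | (3R)-3-(2,2-dimethylchroman-6-yl)-8-(3-methylbut-2-en-1-yl)-2,3-dihydro-4H-chromene-4,7(8H)-dione (cyclohexadienone tautomer, C8 configuration undefined) | CC(C)=CCC1C(=O)C=CC2=C1OC[C@@H](c1ccc3c(c1)CCC(C)(C)O3)C2=O | intermediate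
13 | (3R)-3-(2,2-dimethylchroman-6-yl)-7-hydroxy-8-(3-methylbut-2-en-1-yl)chroman-4-one | CC(C)=CCc1c(O)ccc2c1OC[C@@H](c1ccc3c(c1)CCC(C)(C)O3)C2=O | target

**Step count**
Total steps: 8. Longest linear sequence: 7 steps (steps 1, 2, 3, 4, 5, 7, 8); step 6 is a one-step side branch.

**Steps most likely to fail**

Step 4. The carbene may be captured by the lone pair of the methoxy oxygen (five-membered oxonium ylide followed by methyl shift) or undergo Wolff rearrangement faster than it inserts into the primary C–H bond, or the catalyst may discriminate the carbene faces poorly. The fallback sets out from 4 and returns at 6; it closes ring C by C–O bond formation and sets C3 by reduction. The ortho-methoxy group of 4 is cleaved with BCl3 (CH2Cl2, −78 → 0 °C), chelation to the ketone directing the Lewis acid to this ether, to give 2-(2,2-dimethylchroman-6-yl)-1-[2-hydroxy-4-(triisopropylsilyloxy)phenyl]ethan-1-one F1. Heating F1 with N,N-dimethylformamide dimethyl acetal (toluene, 90 °C) adds C2 and closes ring C to the isoflavone 3-(2,2-dimethylchroman-6-yl)-7-(triisopropylsilyloxy)-4H-chromen-4-one F2. Asymmetric transfer hydrogenation with the enantiomer of RuCl(p-cymene)(TsDPEN) that leads to the 3R series (HCO2H/Et3N, EtOAc, 40 °C) reduces C2=C3 and then the ketone, with dynamic kinetic resolution of the base-labile C3. This should give the cis alcohol (3R,4R)-3-(2,2-dimethylchroman-6-yl)-7-(triisopropylsilyloxy)chroman-4-ol F3. Oxidation with Dess–Martin periodinane (CH2Cl2, 0 °C), which is not basic, restores the ketone and gives 6.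

Step 7. Configuration at C3 may be lost by enolisation under the alkoxide and phenoxide released from the carbonate, and the phenoxide may attack the unsubstituted allyl terminus or the product may re-ionise on palladium to the linear prenyl ether. The fallback sets out from 7 and returns at 13, bypassing steps 7 and 8. Ortho-iodination with benzyltrimethylammonium dichloroiodate and CaCO3 (CH2Cl2/MeOH, rt), a reagent that halogenates phenols but not aryl alkyl ethers such as ring B, should give (3R)-3-(2,2-dimethylchroman-6-yl)-7-hydroxy-8-iodochroman-4-one F4; any 6-iodo isomer is removed at this stage. Stille coupling of F4 with tributyl(3-methylbut-2-en-1-yl)stannane (Pd(PPh3)4, toluene, 100 °C) under neutral conditions then gives 13.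

Step 8. The allyl unit may migrate to C6 instead of C8, or the Lewis acid may ionise the tertiary ether before the shift or close the new ortho-prenyl phenol to a dimethylpyran ring. The fallback sets out from 7 and returns at 13; it uses the unsubstituted allyl group, which cannot ionise to a tertiary cation. O-allylation of 7 with allyl methyl carbonate and Pd(PPh3)4 (THF, 0 °C, the protocol of step 7) gives (3R)-7-(allyloxy)-3-(2,2-dimethylchroman-6-yl)chroman-4-one F5. Thermal Claisen rearrangement (1,2-dichlorobenzene, 180 °C, no amine), which in 7-allyloxychromanones is directed to C8, gives (3R)-8-allyl-3-(2,2-dimethylchroman-6-yl)-7-hydroxychroman-4-one F6. Cross-metathesis of F6 with 2-methylbut-2-ene and the second-generation Grubbs catalyst (CH2Cl2, 40 °C) converts the allyl into the prenyl group and gives 13.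

**Further compounds**
F1 | step 4 | 2-(2,2-dimethylchroman-6-yl)-1-[2-hydroxy-4-(triisopropylsilyloxy)phenyl]ethan-1-one | Oc1cc(O[Si](C(C)C)(C(C)C)C(C)C)ccc1C(=O)Cc1ccc2c(c1)CCC(C)(C)O2
F2 | step 4 | 3-(2,2-dimethylchroman-6-yl)-7-(triisopropylsilyloxy)-4H-chromen-4-one | CC(C)[Si](C(C)C)(C(C)C)Oc1ccc2c(c1)OC=C(c1ccc3c(c1)CCC(C)(C)O3)C2=O
F3 | step 4 | (3R,4R)-3-(2,2-dimethylchroman-6-yl)-7-(triisopropylsilyloxy)chroman-4-ol | CC(C)[Si](C(C)C)(C(C)C)Oc1ccc2c(c1)OC[C@@H](c1ccc3c(c1)CCC(C)(C)O3)[C@H]2O
F4 | step 7 | (3R)-3-(2,2-dimethylchroman-6-yl)-7-hydroxy-8-iodochroman-4-one | Oc1ccc2c(c1I)OC[C@@H](c1ccc3c(c1)CCC(C)(C)O3)C2=O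
F5 | step 8 | (3R)-7-(allyloxy)-3-(2,2-dimethylchroman-6-yl)chroman-4-one | C=CCOc1ccc2c(c1)OC[C@@H](c1ccc3c(c1)CCC(C)(C)O3)C2=O
F6 | step 8 | (3R)-8-allyl-3-(2,2-dimethylchroman-6-yl)-7-hydroxychroman-4-one | C=CCc1c(O)ccc2c1OC[C@@H](c1ccc3c(c1)CCC(C)(C)O3)C2=O
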